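Numbering: chromene O1, C2–C8a; side chain C1'–C12'. The target is 2S,8'S,3'E,6'E. The hardest features are two remote tertiary C–O stereocentres that cannot control each other, an aryl–O bond to a tertiary allylic carbon (C2) that must never ionise, and a labile 1,4-diene/chromenol.
Cuts: C5'–C6' (allyl–alkenyl bond in the middle of the chain), then O1–C8a and C4–C4a of the pyran ring. The C4–C4a bond is traced back to a C4–C8a bond in a para-substituted phenol.
Hidden repeat: C4–C3–C2(Me)(O)–C1'–C2'–C3'=C4'(Me)–C5' and C6'–C7'–C8'(Me)(O)–C9'–C10'–C11'=C12'(Me)–Me are the same dehydrolinalool skeleton with the same absolute sense. One alkynol, (S)-dehydrolinalool, therefore serves as both halves.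
Feature that enables the key step: in the benzene ring O1 stands on C8a para to the C6–OH, C4 stands on the neighbouring C4a, and C8 carries CH3. This is the pattern left by ipso-oxygenation and 1,2-shift (NIH-type) of a 4-alkenyl-3-methylphenol, and the Z-C3=C4 bond holds the C2–OH over C8a.
Forward: geraniol gives the alkynol. West half: C5' hydroxylation, arylation at C4, Z-reduction, then the dihydrofuran spiro ring (dearomatisation) and the pyran ring (1,2-shift, rearomatisation). East half: hydrostannation. The chain is joined last at C5'–C6', followed by deacetylation.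
Stereochemistry: C2 and C8' both come from C3 of one (2S,3S)-epoxygeraniol, and their C–O bonds are never broken, so the mirror image of the target can only arise from two minor enantiomers. 3'E comes from SeO2, 6'E from syn-hydrostannation, and Z-C3=C4 from Lindlar reduction.

Key step: step 7

Remark: geraniol and 4-iodo-3-methylphenol are taken as catalogue compounds. The spiro carbon of the non-isolated spirodienone forms as both epimers, which is of no consequence because it becomes the planar C8a.

Step 1
Reactants: 1 geraniol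
Product: 2 (2S,3S)-2,3-epoxygeraniol
Conditions: Ti(OiPr)4 (5 mol%), L-(+)-diethyl tartrate (6 mol%), t-BuOOH, 4 Å MS, CH2Cl2, −20 °C
Reagents that add atoms: tert-butyl hydroperoxide, CC(C)(C)OO
Why: Katsuki–Sharpless asymmetric epoxidation touches only the alkene of the allylic alcohol, and the L-(+)-tartrate/titanium complex delivers oxygen to the face that gives the (2S,3S)-epoxide, whose C3–O bond later becomes both the C2–O1 and the C8'–OH bond of the target.

Step 2
Reactants: 2 (2S,3S)-2,3-epoxygeraniol
Product: 3 (2S,3R)-3-(chloromethyl)-2-methyl-2-(4-methylpent-3-enyl)oxirane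
Conditions: PPh3, CCl4, NaHCO3 (cat.), reflux
Reagents that add atoms: carbon tetrachloride, ClC(Cl)(Cl)Cl
Why: Appel chlorination replaces the primary hydroxyl under neutral conditions that leave the epoxide, the distal alkene and both stereocentres untouched (the CH carbon only changes its CIP label).

Step 3
Reactants: 3 (2S,3R)-3-(chloromethyl)-2-methyl-2-(4-methylpent-3-enyl)oxirane
Product: 4 (S)-dehydrolinalool [(3S)-3,7-dimethyloct-6-en-1-yn-3-ol]
Conditions: n-BuLi (3.2 equiv), THF, −78 → −30 °C; then H2O
Reagents that add atoms: none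
Why: Base-induced eliminative opening of a 2,3-epoxy chloride followed by dehydrochlorination, a well-used route from epoxy alcohols to propargylic alcohols, forms the terminal alkyne while the tertiary C–O bond stays intact, so the S configuration is retained.

Step 4
Reactants: 4 (S)-dehydrolinalool
Product: 5 (2E,6S)-2,6-dimethyloct-2-en-7-yne-1,6-diol
Conditions: SeO2 (20 mol%), t-BuOOH (2 equiv), salicylic acid (10 mol%), CH2Cl2, 0 °C → rt
Reagents that add atoms: tert-butyl hydroperoxide, CC(C)(C)OO; selenium dioxide (oxygen carrier), O=[Se]=O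
Why: Selenium dioxide allylic hydroxylation (ene reaction, then [2,3]-sigmatropic shift) attacks the only alkene and, as is the rule for gem-dimethyl trisubstituted alkenes, oxidises the E-methyl group, which fixes the later 3'E geometry and puts the oxygen on C5'.

Step 5
Reactants: 5 (2E,6S)-2,6-dimethyloct-2-en-7-yne-1,6-diol; 6 4-iodo-3-methylphenol
Product: 7 4-[(3S,6E)-3,8-dihydroxy-3,7-dimethyloct-6-en-1-ynyl]-3-methylphenol
Conditions: PdCl2(PPh3)2 (2 mol%), CuI (4 mol%), Et3N, THF, rt, Ar
Reagents that add atoms: none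
Why: Sonogashira coupling of a terminal alkyne with an aryl iodide tolerates the free phenol and both alcohols and joins C4 to the ring carbon para to the phenolic OH (the later C8a).

Step 6
Reactants: 7 4-[(3S,6E)-3,8-dihydroxy-3,7-dimethyloct-6-en-1-ynyl]-3-methylphenol
Product: 8 4-[(1Z,3S,6E)-3,8-dihydroxy-3,7-dimethylocta-1,6-dienyl]-3-methylphenol
Conditions: H2 (1 atm), Lindlar catalyst, quinoline, EtOAc, rt
Reagents that add atoms: none
Why: Lindlar semihydrogenation adds H2 syn to the alkyne only, giving the Z-C3=C4 alkene that the pyran ring needs and leaving the trisubstituted alkene alone.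

Step 7
Reactants: 8 4-[(1Z,3S,6E)-3,8-dihydroxy-3,7-dimethylocta-1,6-dienyl]-3-methylphenol
Product: 11 (2S)-2-[(3E)-5-acetoxy-4-methylpent-3-enyl]-2,8-dimethyl-2H-chromen-6-yl acetate, via spirodienone 9 (not isolated), via chromenol diol 10 (not isolated)
Conditions: PhI(OAc)2 (1.0 equiv), CH2Cl2, 0 °C; then BF3·OEt2 (20 mol%), −40 → 0 °C; then pyridine, Ac2O (4 equiv), DMAP (cat.), 0 °C
Reagents that add atoms: acetic anhydride, CC(=O)OC(C)=O
Why: Proposed new method: PhI(OAc)2 binds the phenol oxygen, and the C2–OH, held over the ring by the Z-C3=C4 bond, attacks the para carbon C8a (ipso, 5-exo-trig on the arene C=C) to close the 2,5-dihydrofuran ring of 9, which is the known hypervalent-iodine spiro-etherification of 4-(3-hydroxyalkyl)phenols. BF3 then activates the dienone C=O, and C4 shifts from C8a to the adjacent cationic C4a while the O1 lone pair takes up the charge at C8a, so the five-membered ring expands to the six-membered pyran and loss of H-4a restores the arene; the closest known reaction type is the dienone–phenol rearrangement (p-quinols and p-quinol ethers to 2-substituted hydroquinones, spiro[4.5]decadienones to ring-expanded phenols), extended here to an sp2 migrating carbon inside an oxaspiro ring, which should migrate more readily than alkyl. The only new stereocentre, the spiro C8a, is not controlled and need not be, since it becomes planar again, and C2 keeps its configuration because none of its four bonds is broken. Three selectivities are needed: ipso attack rather than capture at the vinylogous position C3 (secured by the intramolecular five-ring closure, the non-nucleophilic medium and the ortho-methyl twist that decouples the styrene), carbon rather than oxygen migration (only C-migration leaves an oxygen-stabilised cation), and migration to C4a rather than C8 (the C8 methyl blocks rearomatisation there, so that shift is reversible). The oxidant is consumed before the oxidation-prone hydroquinone monoether appears, and the closing acetylation both masks the phenol and turns the C5' alcohol into the leaving group of step 9.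

Step 8
Reactants: 4 (S)-dehydrolinalool
Product: 12 (1E,3S)-3,7-dimethyl-1-(tributylstannyl)octa-1,6-dien-3-ol
Conditions: Bu3SnH (1.1 equiv), PdCl2(PPh3)2 (2 mol%), THF, 0 °C
Reagents that add atoms: tributyltin hydride, CCCC[SnH](CCCC)CCCC
Why: Palladium-catalysed hydrostannation is a syn addition, and the fully substituted carbinol carbon next to the alkyne steers tin to the terminal carbon, so the E-alkenylstannane (later 6'E) should form without protection of the hydroxyl.

Step 9
Reactants: 11 (2S)-2-[(3E)-5-acetoxy-4-methylpent-3-enyl]-2,8-dimethyl-2H-chromen-6-yl acetate; 12 (1E,3S)-3,7-dimethyl-1-(tributylstannyl)octa-1,6-dien-3-ol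
Product: 13 (2S)-2-[(3E,6E,8S)-8-hydroxy-4,8,12-trimethyltrideca-3,6,11-trienyl]-2,8-dimethyl-2H-chromen-6-yl acetate
Conditions: Pd(dba)2 (5 mol%), LiCl (3 equiv), DMF, rt, Ar
Reagents that add atoms: none
Why: Stille coupling of an allylic acetate with an alkenylstannane ionises only the allylic (not the aryl) acetate and joins the alkenyl group to the less hindered CH2 terminus (C5') of the π-allylpalladium with retention of both alkene geometries, under neutral conditions that do not isomerise the 1,4-diene.

Step 10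
Reactants: 13 (2S)-2-[(3E,6E,8S)-8-hydroxy-4,8,12-trimethyltrideca-3,6,11-trienyl]-2,8-dimethyl-2H-chromen-6-yl acetate
Product: 14 (2S)-2-[(3E,6E,8S)-8-hydroxy-4,8,12-trimethyltrideca-3,6,11-trienyl]-2,8-dimethyl-2H-chromen-6-ol (CNP0155965.1)
Conditions: K2CO3 (20 mol%), degassed MeOH, 0 °C, Ar; then aq. NH4Cl
Reagents that add atoms: none
Why: Base-catalysed transesterification cleaves the aryl acetate within the tolerance of the tertiary allylic alcohol, the skipped diene and the chromene, none of which would survive an acidic or oxidative deprotection.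

Compound list
1 | geraniol, (2E)-3,7-dimethylocta-2,6-dien-1-ol | CC(C)=CCC/C(C)=C/CO | starting material
2 | (2S,3S)-2,3-epoxygeraniol, [(2S,3S)-3-methyl-3-(4-methylpent-3-enyl)oxiran-2-yl]methanol | CC(C)=CCC[C@]1(C)O[C@H]1CO | intermediate
3 | (2S,3R)-3-(chloromethyl)-2-methyl-2-(4-methylpent-3-enyl)oxirane | CC(C)=CCC[C@]1(C)O[C@H]1CCl | intermediate
4 | (S)-dehydrolinalool, (3S)-3,7-dimethyloct-6-en-1-yn-3-ol | CC(C)=CCC[C@](C)(O)C#C | intermediate
5 | (2E,6S)-2,6-dimethyloct-2-en-7-yne-1,6-diol | OC/C(C)=C/CC[C@](C)(O)C#C | intermediate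
6 | 4-iodo-3-methylphenol | Cc1cc(O)ccc1I | starting material
7 | 4-[(3S,6E)-3,8-dihydroxy-3,7-dimethyloct-6-en-1-ynyl]-3-methylphenol | OC/C(C)=C/CC[C@](C)(O)C#Cc1ccc(O)cc1C | intermediate
8 | 4-[(1Z,3S,6E)-3,8-dihydroxy-3,7-dimethylocta-1,6-dienyl]-3-methylphenol | OC/C(C)=C/CC[C@](C)(O)/C=C\c1ccc(O)cc1C | intermediate
9 | (2S)-2-[(3E)-5-hydroxy-4-methylpent-3-enyl]-2,6-dimethyl-1-oxaspiro[4.5]deca-3,6,9-trien-8-one (both epimers at spiro C5, centre left undefined) | OC/C(C)=C/CC[C@@]1(C)C=CC2(O1)C=CC(=O)C=C2C | intermediate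
10 | (2S)-2-[(3E)-5-hydroxy-4-methylpent-3-enyl]-2,8-dimethyl-2H-chromen-6-ol | OC/C(C)=C/CC[C@@]1(C)C=Cc2cc(O)cc(C)c2O1 | intermediate
11 | (2S)-2-[(3E)-5-acetoxy-4-methylpent-3-enyl]-2,8-dimethyl-2H-chromen-6-yl acetate | CC(=O)OC/C(C)=C/CC[C@@]1(C)C=Cc2cc(OC(C)=O)cc(C)c2O1 | intermediate
12 | (1E,3S)-3,7-dimethyl-1-(tributylstannyl)octa-1,6-dien-3-ol | CC(C)=CCC[C@](C)(O)/C=C/[Sn](CCCC)(CCCC)CCCC | intermediate
13 | (2S)-2-[(3E,6E,8S)-8-hydroxy-4,8,12-trimethyltrideca-3,6,11-trienyl]-2,8-dimethyl-2H-chromen-6-yl acetate | CC(C)=CCC[C@](C)(O)/C=C/C/C(C)=C/CC[C@@]1(C)C=Cc2cc(OC(C)=O)cc(C)c2O1 | intermediate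
14 | (2S)-2-[(3E,6E,8S)-8-hydroxy-4,8,12-trimethyltrideca-3,6,11-trienyl]-2,8-dimethyl-2H-chromen-6-ol | CC(C)=CCC[C@](C)(O)/C=C/C/C(C)=C/CC[C@@]1(C)C=Cc2cc(O)cc(C)c2O1 | target

Total step count: 10. Longest linear sequence: 9 steps (1, 2, 3, 4, 5, 6, 7, 9, 10).

Steps most likely to fail

(i) Step 7 (labelled step).
- What may go wrong: the oxidised phenol may be captured at the vinylogous position C3 or by acetate instead of by ipso ring closure. Oxygen may migrate instead of carbon. Acid may ionise the tertiary allylic O1–C2 bond and erode the C2 configuration.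
- Fallback: it uses known chemistry only, sets out from 5, and comes back at 10, which is acetylated to 11 as in the last stage of step 7.
- Commercial 2-bromo-1-iodo-3-methylbenzene is borylated at its only unhindered C–H ([Ir(OMe)(cod)]2, dtbpy, B2pin2) to 2-(4-bromo-3-iodo-5-methylphenyl)-4,4,5,5-tetramethyl-1,3,2-dioxaborolane F1. This is oxidised (Oxone, aqueous acetone) to 4-bromo-3-iodo-5-methylphenol F2.
- Sonogashira coupling of 5 at the C–I bond gives 4-bromo-3-[(3S,6E)-3,8-dihydroxy-3,7-dimethyloct-6-en-1-ynyl]-5-methylphenol F3. Lindlar reduction gives 4-bromo-3-[(1Z,3S,6E)-3,8-dihydroxy-3,7-dimethylocta-1,6-dienyl]-5-methylphenol F4.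
- TBSCl/imidazole (2 equiv) gives (1Z,3S,6E)-1-[2-bromo-5-(tert-butyldimethylsilyloxy)-3-methylphenyl]-8-(tert-butyldimethylsilyloxy)-3,7-dimethylocta-1,6-dien-3-ol F5, with the tertiary hydroxyl left free.
- Palladium-catalysed intramolecular C–O coupling of the tertiary alcohol with the aryl bromide (Pd(OAc)2, bulky di-tert-butylbiarylphosphine, Cs2CO3, toluene, 80 °C) closes the pyran ring with the C2–O bond intact. It gives (2S)-6-(tert-butyldimethylsilyloxy)-2-[(3E)-5-(tert-butyldimethylsilyloxy)-4-methylpent-3-enyl]-2,8-dimethyl-2H-chromene F6, and TBAF then releases 10.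

(ii) Step 9.
- What may go wrong: syn/anti equilibration of the 2-methyl-substituted π-allylpalladium may cost the 3'E geometry. Coupling may occur at C3' instead of C5'. Palladium(0) may open the allylic aryl ether O1–C2.
- Fallback: it avoids π-allyl metal species, sets out from 11, and comes back at 14.
- Methanolysis of 11 (K2CO3, MeOH) gives 10. Phase-transfer acylation of the phenoxide only (PivCl, aq. NaOH, Bu4NHSO4, CH2Cl2) gives (2S)-2-[(3E)-5-hydroxy-4-methylpent-3-enyl]-2,8-dimethyl-2H-chromen-6-yl pivalate F7.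
- Appel bromination (CBr4, PPh3, 0 °C) gives (2S)-2-[(3E)-5-bromo-4-methylpent-3-enyl]-2,8-dimethyl-2H-chromen-6-yl pivalate F8.
- Copper-mediated SN2 alkynylation with 4 (CuI, NaI, Cs2CO3, DMF, rt) gives (2S)-2-[(3E,8S)-8-hydroxy-4,8,12-trimethyltrideca-3,11-dien-6-ynyl]-2,8-dimethyl-2H-chromen-6-yl pivalate F9.
- Hydroxyl-directed trans-hydroalumination (Red-Al, THF, 0 °C → rt) reduces only the propargylic alkyne to the 6'E alkene and cleaves the pivalate in the same operation, giving 14.

(iii) Step 6.
- What may go wrong: over-reduction, stalling on the hindered ortho-methyl aryl alkyne, or partial Z-to-E isomerisation on the catalyst.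
- Fallback: the Z alkene is built before the aryl group is attached. The fallback sets out from 5 and comes back at 8.
- 5 is iodinated at the alkyne terminus (NIS, AgNO3 cat., acetone) to (2E,6S)-8-iodo-2,6-dimethyloct-2-en-7-yne-1,6-diol F10.
- Diimide (2-nitrobenzenesulfonylhydrazide, Et3N) reduces the iodoalkyne to (2E,6S,7Z)-8-iodo-2,6-dimethylocta-2,7-diene-1,6-diol F11.
- Suzuki–Miyaura coupling with commercial (4-hydroxy-2-methylphenyl)boronic acid (Pd(PPh3)4, aq. K2CO3, THF) proceeds with retention of the alkene geometry to 8.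

Further compounds
F1 | step 7 | 2-(4-bromo-3-iodo-5-methylphenyl)-4,4,5,5-tetramethyl-1,3,2-dioxaborolane | Cc1cc(B2OC(C)(C)C(C)(C)O2)cc(I)c1Br
F2 | step 7 | 4-bromo-3-iodo-5-methylphenol | Cc1cc(O)cc(I)c1Br
F3 | step 7 | 4-bromo-3-[(3S,6E)-3,8-dihydroxy-3,7-dimethyloct-6-en-1-ynyl]-5-methylphenol | OC/C(C)=C/CC[C@](C)(O)C#Cc1cc(O)cc(C)c1Br
F4 | step 7 | 4-bromo-3-[(1Z,3S,6E)-3,8-dihydroxy-3,7-dimethylocta-1,6-dienyl]-5-methylphenol | OC/C(C)=C/CC[C@](C)(O)/C=C\c1cc(O)cc(C)c1Br
F5 | step 7 | (1Z,3S,6E)-1-[2-bromo-5-(tert-butyldimethylsilyloxy)-3-methylphenyl]-8-(tert-butyldimethylsilyloxy)-3,7-dimethylocta-1,6-dien-3-ol | CC(C)(C)[Si](C)(C)OC/C(C)=C/CC[C@](C)(O)/C=C\c1cc(O[Si](C)(C)C(C)(C)C)cc(C)c1Br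
F6 | step 7 | (2S)-6-(tert-butyldimethylsilyloxy)-2-[(3E)-5-(tert-butyldimethylsilyloxy)-4-methylpent-3-enyl]-2,8-dimethyl-2H-chromene | CC(C)(C)[Si](C)(C)OC/C(C)=C/CC[C@@]1(C)C=Cc2cc(O[Si](C)(C)C(C)(C)C)cc(C)c2O1
F7 | step 9 | (2S)-2-[(3E)-5-hydroxy-4-methylpent-3-enyl]-2,8-dimethyl-2H-chromen-6-yl pivalate | OC/C(C)=C/CC[C@@]1(C)C=Cc2cc(OC(=O)C(C)(C)C)cc(C)c2O1
F8 | step 9 | (2S)-2-[(3E)-5-bromo-4-methylpent-3-enyl]-2,8-dimethyl-2H-chromen-6-yl pivalate | BrC/C(C)=C/CC[C@@]1(C)C=Cc2cc(OC(=O)C(C)(C)C)cc(C)c2O1
F9 | step 9 | (2S)-2-[(3E,8S)-8-hydroxy-4,8,12-trimethyltrideca-3,11-dien-6-ynyl]-2,8-dimethyl-2H-chromen-6-yl pivalate | CC(C)=CCC[C@](C)(O)C#CC/C(C)=C/CC[C@@]1(C)C=Cc2cc(OC(=O)C(C)(C)C)cc(C)c2O1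
F10 | step 6 | (2E,6S)-8-iodo-2,6-dimethyloct-2-en-7-yne-1,6-diol | OC/C(C)=C/CC[C@](C)(O)C#CI
F11 | step 6 | (2E,6S,7Z)-8-iodo-2,6-dimethylocta-2,7-diene-1,6-diol | OC/C(C)=C/CC[C@](C)(O)/C=C\I
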